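**Strategy.** The dihydrofuran ring (O1, C2, C3, C3a, C7a) is closed last, by forming the C2–C3 bond: a diaryl rhodium carbene at C3 inserts into a benzylic ether C–H that becomes C2–H. The step exploits the fact that C3a of the benzo ring lies between two oxygens (O1 and the oxygen on C4): both carry the same 4-silyloxy-3-methoxybenzyl arm, so either arm gives the same ring, and the unused arm later falls off together with the silyl groups. The precursor is an open-chain diaryl ketone hydrazone, oxidised in the flask to the diazo compound. One operation closes the ring and sets C3 under catalyst control; C2 is equilibrated to trans in the last step.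

Key step: step 9

Remark on notation: benzofuran numbering is used (O1, C2, C3, C3a, C4 to C7, C7a); TIPS = triisopropylsilyl; G = 3-methoxy-4-(triisopropylsilyloxy)phenyl.
Assumption: the enantiomer of Rh2(PTAD)4 that induces the (3S) configuration on this substrate is used in step 9.
Assumption: vanillin, 4-bromo-3,5-dimethoxybenzaldehyde and 3,5-dihydroxybenzonitrile are taken as commercially available.

**Step 1**
Reactants: 1 vanillin (4-hydroxy-3-methoxybenzaldehyde)
Product: 2 3-methoxy-4-(triisopropylsilyloxy)benzaldehyde (G–CHO)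
Conditions: TIPSCl, imidazole, DMF, rt
Reagents that add atoms: triisopropylsilyl chloride, CC(C)[Si](Cl)(C(C)C)C(C)C
Why: Imidazole-promoted silylation of the phenol; the bulky TIPS ether is chosen because it should survive the organolithium, alkoxide and hydrazine steps that follow.

**Step 2**
Reactants: 2 3-methoxy-4-(triisopropylsilyloxy)benzaldehyde
Product: 3 [3-methoxy-4-(triisopropylsilyloxy)phenyl]methanol (G–CH2OH)
Conditions: NaBH4, MeOH, 0 °C
Reagents that add atoms: none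
Why: Borohydride reduction of an aromatic aldehyde, to which the aryl silyl ether is inert at 0 °C.

**Step 3**
Reactants: 3 [3-methoxy-4-(triisopropylsilyloxy)phenyl]methanol
Product: 4 diethyl {[3-methoxy-4-(triisopropylsilyloxy)phenyl]methyl}phosphonate
Conditions: P(OEt)3, ZnI2, toluene, reflux
Reagents that add atoms: triethyl phosphite, CCOP(OCC)OCC
Why: ZnI2-mediated direct phosphonylation of an electron-rich benzylic alcohol (transesterification to the benzyl phosphite followed by a Michaelis–Arbuzov-type rearrangement through the stabilised benzylic cation).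

**Step 4**
Reactants: 5 4-bromo-3,5-dimethoxybenzaldehyde
Product: 6 4-bromo-3,5-dihydroxybenzaldehyde
Conditions: BBr3, CH2Cl2, −78 °C → rt; H2O
Reagents that add atoms: none
Why: Lewis acid demethylation of both aryl methyl ethers by BBr3, the aldehyde being returned on aqueous work-up.

**Step 5**
Reactants: 6 4-bromo-3,5-dihydroxybenzaldehyde; 3 [3-methoxy-4-(triisopropylsilyloxy)phenyl]methanol (2.3 equiv)
Product: 7 4-bromo-3,5-bis{[3-methoxy-4-(triisopropylsilyloxy)phenyl]methoxy}benzaldehyde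
Conditions: PPh3, DIAD, THF, 0 °C → rt
Reagents that add atoms: none
Why: Double Mitsunobu etherification of two acidic phenols with a primary benzylic alcohol under neutral conditions that spare the aldehyde and the silyl ethers.

**Step 6**
Reactants: 7 the bis(benzyl ether) aldehyde; 4 the benzylphosphonate
Product: 8 (E)-2-bromo-1,3-bis{[3-methoxy-4-(triisopropylsilyloxy)phenyl]methoxy}-5-{2-[3-methoxy-4-(triisopropylsilyloxy)phenyl]ethenyl}benzene
Conditions: KOtBu, THF, 0 °C → rt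
Reagents that add atoms: none
Why: Horner–Wadsworth–Emmons olefination of a benzylphosphonate anion with a non-enolisable aryl aldehyde, which should give the E-stilbene.

**Step 7**
Reactants: 9 3,5-dihydroxybenzonitrile
Product: 10 3,5-bis(triisopropylsilyloxy)benzonitrile
Conditions: TIPSCl, imidazole, DMF, rt
Reagents that add atoms: triisopropylsilyl chloride, CC(C)[Si](Cl)(C(C)C)C(C)C
Why: Imidazole-promoted silylation of both phenols, the nitrile being untouched.

**Step 8**
Reactants: 8 the stilbene aryl bromide; 10 3,5-bis(triisopropylsilyloxy)benzonitrile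
Product: 14 hydrazone (C=N–NH2) of [3,5-bis(triisopropylsilyloxy)phenyl] [2,6-bis(G-methoxy)-4-{(E)-2-G-ethenyl}phenyl] ketone, via aryllithium 11 (not isolated), via N-lithio ketimine 12 (not isolated), via N-unsubstituted ketimine 13 (not isolated)
Conditions: n-BuLi (1.05 equiv), THF, −78 °C; 10, −78 → 0 °C; then AcOH, N2H4·H2O, EtOH, 60 °C
Reagents that add atoms: hydrazine (used as the hydrate), NN
Why: Bromine–lithium exchange at −78 °C should outpace carbolithiation of the stilbene and benzylic deprotonation, the aryllithium adds once to the nitrile to give an N-lithio ketimine that cannot over-add, and the protonated N-unsubstituted ketimine exchanges with hydrazine (transimination with loss of ammonia) more readily than the hindered 2,6-dialkoxy ketone would condense.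

**Step 9**
Reactants: 14 the diaryl ketone hydrazone
Product: 16 (2R,3S)-cis-2-G-3-[3,5-bis(triisopropylsilyloxy)phenyl]-4-(G-methoxy)-6-[(E)-2-G-ethenyl]-2,3-dihydro-1-benzofuran, via diaryldiazomethane 15 (not isolated)
Conditions: MnO2 (activated, 8 equiv), CH2Cl2, 0 °C, dark; filtration (Celite); slow addition to Rh2(PTAD)4 (1 mol %, enantiomer chosen for 16), CH2Cl2, 0 °C → rt
Reagents that add atoms: none
Why: MnO2 dehydrogenates the hydrazone to the diaryldiazomethane 15, which the chiral dirhodium carboxylate converts with loss of N2 into a donor/donor rhodium carbene at C3; this carbene inserts into a C–H bond of one of the two O–CH2–aryl arms through a hydride-transfer-like three-centre transition state, forming the C2–C3 bond. The closest known reaction type is the enantioselective intramolecular 1,5 C–H insertion of donor/donor rhodium carbenes, generated from 2-benzyloxybenzophenone hydrazones, to give 2,3-diaryl-2,3-dihydrobenzofurans. The dihydrofuran ring is closed in the 1,5-insertion mode, its five atoms being the carbene carbon C3, C3a, C7a, O1 and the inserting carbon C2. C3 is controlled by the catalyst, whose chiral carboxylate pocket selects one face of the carbene and with it one of the two diastereotopic hydrogens; C2 follows from the compact insertion geometry as the cis isomer, which is of no consequence because C2 is equilibrated in step 10. The step needs site selectivity for the ether C–H, secured by activation through the adjacent oxygen and the electron-rich aryl group and by the five-membered geometry (the two arms interchange by rotation about the C3–C3a bond and cannot give regioisomers). It also needs chemoselectivity over azine formation and cyclopropanation of the stilbene, secured by the low electrophilicity and bulk of the diaryl carbene, the hindered trans-disubstituted alkene and slow addition of 15 at high dilution.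

**Step 10**
Reactants: 16 the cis-dihydrobenzofuran
Product: 17 Bisisorhapontigenin B, 5-[(2S,3S)-4-hydroxy-2-(4-hydroxy-3-methoxyphenyl)-6-[(E)-2-(4-hydroxy-3-methoxyphenyl)ethenyl]-2,3-dihydro-1-benzofuran-3-yl]benzene-1,3-diol
Conditions: TBAF (7 equiv), THF/MeOH, argon, 0 °C → rt, then 40 °C; AcOH quench
Reagents that add atoms: none
Why: Fluoride removes the five aryl silyl groups, the freed 4-oxidobenzyl ether on the C4 oxygen then fragments by 1,6-elimination (its quinone methide being captured by methanol), and the same phenoxide-driven reversible quinone methide opening and 5-exo-trig oxa-Michael reclosure of the O1–C2 bond should equilibrate C2 to the thermodynamically preferred 2,3-trans isomer while C3, set in step 9, is untouched.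

**Compound list**

1 | vanillin (4-hydroxy-3-methoxybenzaldehyde) | COc1cc(C=O)ccc1O | starting material
2 | 3-methoxy-4-(triisopropylsilyloxy)benzaldehyde | COc1cc(C=O)ccc1O[Si](C(C)C)(C(C)C)C(C)C | intermediate
3 | [3-methoxy-4-(triisopropylsilyloxy)phenyl]methanol | COc1cc(CO)ccc1O[Si](C(C)C)(C(C)C)C(C)C | intermediate
4 | diethyl {[3-methoxy-4-(triisopropylsilyloxy)phenyl]methyl}phosphonate | CCOP(=O)(OCC)Cc1ccc(O[Si](C(C)C)(C(C)C)C(C)C)c(OC)c1 | intermediate
5 | 4-bromo-3,5-dimethoxybenzaldehyde | COc1cc(C=O)cc(OC)c1Br | starting material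
6 | 4-bromo-3,5-dihydroxybenzaldehyde | O=Cc1cc(O)c(Br)c(O)c1 | intermediate
7 | 4-bromo-3,5-bis{[3-methoxy-4-(triisopropylsilyloxy)phenyl]methoxy}benzaldehyde | O=Cc1cc(OCc2ccc(O[Si](C(C)C)(C(C)C)C(C)C)c(OC)c2)c(Br)c(OCc2ccc(O[Si](C(C)C)(C(C)C)C(C)C)c(OC)c2)c1 | intermediate
8 | (E)-2-bromo-1,3-bis{[3-methoxy-4-(triisopropylsilyloxy)phenyl]methoxy}-5-{2-[3-methoxy-4-(triisopropylsilyloxy)phenyl]ethenyl}benzene | COc1cc(/C=C/c2cc(OCc3ccc(O[Si](C(C)C)(C(C)C)C(C)C)c(OC)c3)c(Br)c(OCc3ccc(O[Si](C(C)C)(C(C)C)C(C)C)c(OC)c3)c2)ccc1O[Si](C(C)C)(C(C)C)C(C)C | intermediate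
9 | 3,5-dihydroxybenzonitrile | N#Cc1cc(O)cc(O)c1 | starting material
10 | 3,5-bis(triisopropylsilyloxy)benzonitrile | N#Cc1cc(O[Si](C(C)C)(C(C)C)C(C)C)cc(O[Si](C(C)C)(C(C)C)C(C)C)c1 | intermediate
11 | aryllithium: compound 8 with lithium in place of bromine | COc1cc(/C=C/c2cc(OCc3ccc(O[Si](C(C)C)(C(C)C)C(C)C)c(OC)c3)c([Li])c(OCc3ccc(O[Si](C(C)C)(C(C)C)C(C)C)c(OC)c3)c2)ccc1O[Si](C(C)C)(C(C)C)C(C)C | intermediate
12 | N-lithio ketimine: lithium salt of compound 13 | COc1cc(/C=C/c2cc(OCc3ccc(O[Si](C(C)C)(C(C)C)C(C)C)c(OC)c3)c(C(=N[Li])c3cc(O[Si](C(C)C)(C(C)C)C(C)C)cc(O[Si](C(C)C)(C(C)C)C(C)C)c3)c(OCc3ccc(O[Si](C(C)C)(C(C)C)C(C)C)c(OC)c3)c2)ccc1O[Si](C(C)C)(C(C)C)C(C)C | intermediate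
13 | N-unsubstituted ketimine: [3,5-bis(triisopropylsilyloxy)phenyl][2,6-bis(G-methoxy)-4-{(E)-2-G-ethenyl}phenyl]methanimine | COc1cc(/C=C/c2cc(OCc3ccc(O[Si](C(C)C)(C(C)C)C(C)C)c(OC)c3)c(C(=N)c3cc(O[Si](C(C)C)(C(C)C)C(C)C)cc(O[Si](C(C)C)(C(C)C)C(C)C)c3)c(OCc3ccc(O[Si](C(C)C)(C(C)C)C(C)C)c(OC)c3)c2)ccc1O[Si](C(C)C)(C(C)C)C(C)C | intermediate
14 | hydrazone (C=N–NH2) of the corresponding diaryl ketone | COc1cc(/C=C/c2cc(OCc3ccc(O[Si](C(C)C)(C(C)C)C(C)C)c(OC)c3)c(C(=NN)c3cc(O[Si](C(C)C)(C(C)C)C(C)C)cc(O[Si](C(C)C)(C(C)C)C(C)C)c3)c(OCc3ccc(O[Si](C(C)C)(C(C)C)C(C)C)c(OC)c3)c2)ccc1O[Si](C(C)C)(C(C)C)C(C)C | intermediate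
15 | diaryldiazomethane: compound 14 with C=N2 in place of C=N–NH2 | COc1cc(/C=C/c2cc(OCc3ccc(O[Si](C(C)C)(C(C)C)C(C)C)c(OC)c3)c(C(=[N+]=[N-])c3cc(O[Si](C(C)C)(C(C)C)C(C)C)cc(O[Si](C(C)C)(C(C)C)C(C)C)c3)c(OCc3ccc(O[Si](C(C)C)(C(C)C)C(C)C)c(OC)c3)c2)ccc1O[Si](C(C)C)(C(C)C)C(C)C | intermediate
16 | (2R,3S)-cis-2-G-3-[3,5-bis(triisopropylsilyloxy)phenyl]-4-(G-methoxy)-6-[(E)-2-G-ethenyl]-2,3-dihydro-1-benzofuran | COc1cc(/C=C/c2cc(OCc4ccc(O[Si](C(C)C)(C(C)C)C(C)C)c(OC)c4)c3c(c2)O[C@@H](c2ccc(O[Si](C(C)C)(C(C)C)C(C)C)c(OC)c2)[C@H]3c2cc(O[Si](C(C)C)(C(C)C)C(C)C)cc(O[Si](C(C)C)(C(C)C)C(C)C)c2)ccc1O[Si](C(C)C)(C(C)C)C(C)C | intermediate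
17 | Bisisorhapontigenin B, (2S,3S)-trans | COc1cc(/C=C/c2cc(O)c3c(c2)O[C@H](c2ccc(O)c(OC)c2)[C@H]3c2cc(O)cc(O)c2)ccc1O | target

**Step count.** Total: 10 steps. Longest linear sequence: 7 steps (steps 1, 2, 5, 6, 8, 9, 10).

**Steps most likely to fail**

Step 9. The carbene may be consumed by a second molecule of diazo compound (azine formation) or by the stilbene double bond of another molecule instead of inserting. The fallback installs the stilbene only after the ring closure. Setting out from 7, the aldehyde is masked as the 1,3-dioxolane F1 (ethylene glycol, PPTS, benzene, reflux). Bromine–lithium exchange as in step 8 gives the aryllithium F2, addition to 10 gives the N-lithio ketimine F3 and, on protonation, the N-unsubstituted ketimine F4, and hydrazinolysis gives the hydrazone F5. MnO2 then gives the diazo compound F6, and Rh2(PTAD)4 (whichever enantiomer gives the (3S) product) the cis-dihydrobenzofuran acetal F7. PPTS in wet acetone frees the aldehyde F8, and the Horner–Wadsworth–Emmons reaction of F8 with 4 (KOtBu, THF, 0 °C) comes back to the route at 16.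

Step 10. Under basic conditions the ring-opened quinone methide may lose the C3 proton (tautomerisation to a triarylethylene, which erases the C3 stereocentre), or the quinone methide released from the arm may alkylate the polyphenol at carbon. The fallback uses acid first and fluoride second. Setting out from 16, TFA in CH2Cl2 with pentamethylbenzene as cation scavenger at 0 °C cleaves the residual arm as a 4-alkoxybenzyl-type ether and epimerises C2 by ionisation and reclosure, giving the trans phenol F9. Buffered desilylation (TBAF/AcOH, THF, 0 °C), in which no free phenoxide persists, then comes back to the route at 17.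

Step 8. Exchange of the hindered ketimine with hydrazine may stall, and prolonged heating with hydrazine may strip aryl silyl groups. The fallback avoids free hydrazine. Setting out from 13 (made as in step 8 and not treated with hydrazine), hydrolysis with aqueous oxalic acid in THF gives the diaryl ketone F10. 1,2-Bis(tert-butyldimethylsilyl)hydrazine with catalytic Sc(OTf)3 gives the N-silyl hydrazone F11, and oxidation with (difluoroiodo)benzene and 2-chloropyridine in CH2Cl2 at −78 °C gives the diazo compound, so that the route is rejoined at 15.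

**Further compounds**

F1 | step 9 | 2-[4-bromo-3,5-bis(G-methoxy)phenyl]-1,3-dioxolane | Brc1c(OCc2ccc(O[Si](C(C)C)(C(C)C)C(C)C)c(OC)c2)cc(C2OCCO2)cc1OCc1ccc(O[Si](C(C)C)(C(C)C)C(C)C)c(OC)c1
F2 | step 9 | aryllithium: F1 with lithium in place of bromine | [Li]c1c(OCc2ccc(O[Si](C(C)C)(C(C)C)C(C)C)c(OC)c2)cc(C2OCCO2)cc1OCc1ccc(O[Si](C(C)C)(C(C)C)C(C)C)c(OC)c1
F3 | step 9 | N-lithio ketimine: lithium salt of F4 | [Li]N=C(c1cc(O[Si](C(C)C)(C(C)C)C(C)C)cc(O[Si](C(C)C)(C(C)C)C(C)C)c1)c1c(OCc2ccc(O[Si](C(C)C)(C(C)C)C(C)C)c(OC)c2)cc(C2OCCO2)cc1OCc1ccc(O[Si](C(C)C)(C(C)C)C(C)C)c(OC)c1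
F4 | step 9 | [3,5-bis(triisopropylsilyloxy)phenyl][2,6-bis(G-methoxy)-4-(1,3-dioxolan-2-yl)phenyl]methanimine | N=C(c1cc(O[Si](C(C)C)(C(C)C)C(C)C)cc(O[Si](C(C)C)(C(C)C)C(C)C)c1)c1c(OCc2ccc(O[Si](C(C)C)(C(C)C)C(C)C)c(OC)c2)cc(C2OCCO2)cc1OCc1ccc(O[Si](C(C)C)(C(C)C)C(C)C)c(OC)c1
F5 | step 9 | hydrazone (C=N–NH2) corresponding to F4 | NN=C(c1cc(O[Si](C(C)C)(C(C)C)C(C)C)cc(O[Si](C(C)C)(C(C)C)C(C)C)c1)c1c(OCc2ccc(O[Si](C(C)C)(C(C)C)C(C)C)c(OC)c2)cc(C2OCCO2)cc1OCc1ccc(O[Si](C(C)C)(C(C)C)C(C)C)c(OC)c1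
F6 | step 9 | diaryldiazomethane corresponding to F5 | [N-]=[N+]=C(c1cc(O[Si](C(C)C)(C(C)C)C(C)C)cc(O[Si](C(C)C)(C(C)C)C(C)C)c1)c1c(OCc2ccc(O[Si](C(C)C)(C(C)C)C(C)C)c(OC)c2)cc(C2OCCO2)cc1OCc1ccc(O[Si](C(C)C)(C(C)C)C(C)C)c(OC)c1
F7 | step 9 | (2R,3S)-cis-2-G-3-[3,5-bis(triisopropylsilyloxy)phenyl]-4-(G-methoxy)-6-(1,3-dioxolan-2-yl)-2,3-dihydro-1-benzofuran | O1CCOC1c1cc(OCc3ccc(O[Si](C(C)C)(C(C)C)C(C)C)c(OC)c3)c2c(c1)O[C@@H](c1ccc(O[Si](C(C)C)(C(C)C)C(C)C)c(OC)c1)[C@H]2c1cc(O[Si](C(C)C)(C(C)C)C(C)C)cc(O[Si](C(C)C)(C(C)C)C(C)C)c1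
F8 | step 9 | (2R,3S)-cis-2-G-3-[3,5-bis(triisopropylsilyloxy)phenyl]-4-(G-methoxy)-2,3-dihydro-1-benzofuran-6-carbaldehyde | O=Cc1cc(OCc3ccc(O[Si](C(C)C)(C(C)C)C(C)C)c(OC)c3)c2c(c1)O[C@@H](c1ccc(O[Si](C(C)C)(C(C)C)C(C)C)c(OC)c1)[C@H]2c1cc(O[Si](C(C)C)(C(C)C)C(C)C)cc(O[Si](C(C)C)(C(C)C)C(C)C)c1
F9 | step 10 | (2S,3S)-trans-2-G-3-[3,5-bis(triisopropylsilyloxy)phenyl]-6-[(E)-2-G-ethenyl]-2,3-dihydro-1-benzofuran-4-ol | COc1cc(/C=C/c2cc(O)c3c(c2)O[C@H](c2ccc(O[Si](C(C)C)(C(C)C)C(C)C)c(OC)c2)[C@H]3c2cc(O[Si](C(C)C)(C(C)C)C(C)C)cc(O[Si](C(C)C)(C(C)C)C(C)C)c2)ccc1O[Si](C(C)C)(C(C)C)C(C)C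
F10 | step 8 | [3,5-bis(triisopropylsilyloxy)phenyl][2,6-bis(G-methoxy)-4-{(E)-2-G-ethenyl}phenyl]methanone | COc1cc(/C=C/c2cc(OCc3ccc(O[Si](C(C)C)(C(C)C)C(C)C)c(OC)c3)c(C(=O)c3cc(O[Si](C(C)C)(C(C)C)C(C)C)cc(O[Si](C(C)C)(C(C)C)C(C)C)c3)c(OCc3ccc(O[Si](C(C)C)(C(C)C)C(C)C)c(OC)c3)c2)ccc1O[Si](C(C)C)(C(C)C)C(C)C
F11 | step 8 | N-(tert-butyldimethylsilyl)hydrazone of F10 | COc1cc(/C=C/c2cc(OCc3ccc(O[Si](C(C)C)(C(C)C)C(C)C)c(OC)c3)c(C(=NN[Si](C)(C)C(C)(C)C)c3cc(O[Si](C(C)C)(C(C)C)C(C)C)cc(O[Si](C(C)C)(C(C)C)C(C)C)c3)c(OCc3ccc(O[Si](C(C)C)(C(C)C)C(C)C)c(OC)c3)c2)ccc1O[Si](C(C)C)(C(C)C)C(C)C
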